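Plakortolide S (numbering: C1 lactone carbonyl through C6 peroxy carbon) is cut twice. The 1,2-dioxane is closed last, by conjugate addition of a C6 hydroperoxide to C3 of a butenolide. The γ-lactone ring (O, C1, C2, C3, C4) offers one feature: on one side C1 and C4 are bridged by the ring oxygen alone, so deleting that oxygen reveals a 2,2-disubstituted cyclobutanone. The key step stitches an ethylene unit (C2–C3, from EtMgBr) between acyl carbon C1 and oxygen-bearing C4 of an alkylated lactic acid dioxolanone. Cyclopropanol formation makes C1–C2, and an invertive ring expansion that expels the C4 oxygen makes C3–C4. Baeyer–Villiger oxidation then returns the oxygen with retention.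

Key step: step 5

Remark on numbering: C1 = lactone C=O, C2 = its CH2, C3 = CH–OO, C4 = C(CH3)–O(lactone), C5 = ring CH2, C6 = C(CH3)–OO; the target is (3R,4R,6S).
Remark on C6: no known peroxidation tells apart the two alkyl arms at C6, so C6 is made as both epimers in step 8 and the 6S epimer is collected by chromatography after ring closure in step 9.

Step 1
Reactants: 1 (4-bromophenoxy)(tert-butyl)dimethylsilane; 2 1,9-dibromononane
Product: 4 [4-(9-bromononyl)phenoxy](tert-butyl)dimethylsilane, via arylmagnesium bromide 3 (not isolated)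
Conditions: Mg, THF, reflux; then 2 (3 equiv), Li2CuCl4 (3 mol %), THF, 0 °C
Reagents that add atoms: none
Why: Kochi-type copper-catalysed coupling of an aryl Grignard reagent with a primary alkyl bromide, in which the excess of 2 keeps the second bromide untouched; no stereocenter is formed.

Step 2
Reactants: 4 [4-(9-bromononyl)phenoxy](tert-butyl)dimethylsilane; 5 3-bromo-2-(bromomethyl)prop-1-ene
Product: 7 tert-butyl{4-[11-(bromomethyl)dodec-11-en-1-yl]phenoxy}dimethylsilane, via alkylmagnesium bromide 6 (not isolated)
Conditions: Mg, THF; then inverse addition to 5 (3 equiv), Li2CuCl4 (5 mol %), THF, −30 °C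
Reagents that add atoms: none
Why: Copper-catalysed allylic substitution on a symmetrical bis-allylic dibromide, where SN2 and SN2' attack give the same product and inverse addition to excess 5 limits a second substitution.

Step 3
Reactants: 8 (S)-lactic acid; 9 pivalaldehyde
Product: 10 (2S,5S)-2-tert-butyl-5-methyl-1,3-dioxolan-4-one
Conditions: TsOH·H2O (cat.), H2SO4 (cat.), pentane, reflux, Dean–Stark; crystallisation from pentane/Et2O at −78 °C
Reagents that add atoms: none
Why: Acid-catalysed acetalisation (Seebach self-regeneration of stereocenters), in which C5 keeps the lactic acid configuration and the acetal center forms mainly cis under thermodynamic control, the cis isomer being purified by crystallisation.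

Step 4
Reactants: 10 (2S,5S)-2-tert-butyl-5-methyl-1,3-dioxolan-4-one; 7 tert-butyl{4-[11-(bromomethyl)dodec-11-en-1-yl]phenoxy}dimethylsilane
Product: 12 (2S,5R)-2-tert-butyl-5-methyl-5-{2-methylidene-12-[4-(tert-butyldimethylsilyloxy)phenyl]dodecyl}-1,3-dioxolan-4-one, via lithium enolate 11 (not isolated)
Conditions: LDA, THF, −78 °C; then 7, −78 to −30 °C
Reagents that add atoms: none
Why: Seebach alkylation, in which the planar enolate is attacked by the allylic bromide on the face anti to the tert-butyl group, so that the quaternary center (the later C4) is set as 5R without any need to tell methyl from CH2R.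

Step 5
Reactants: 12 (2S,5R)-2-tert-butyl-5-methyl-5-{2-methylidene-12-[4-(tert-butyldimethylsilyloxy)phenyl]dodecyl}-1,3-dioxolan-4-one
Product: 14 (2S)-2-methyl-2-{2-methylidene-12-[4-(tert-butyldimethylsilyloxy)phenyl]dodecyl}cyclobutan-1-one, via cyclopropanol diol 13 (not isolated)
Conditions: EtMgBr (5 equiv, slow addition), Ti(OiPr)4 (0.5 equiv), THF, 0 °C to rt; then 10% aq H2SO4, 0 °C to rt
Reagents that add atoms: ethylmagnesium bromide CC[Mg]Br
Why: Proposed new method: EtMgBr and Ti(OiPr)4 form a titanacyclopropane, an ethylene 1,2-dianion, whose first carbon adds to the lactone carbonyl C1 of 12 (new C1–C2 bond) with loss of the acetal oxygen, which falls apart to pivalaldehyde and the C4 alkoxide, and whose second carbon closes cyclopropanol 13 by 3-exo-trig attack on the resulting ketone (Kulinkovich reaction). On the acidic quench the tertiary C4–OH is protonated and leaves while the antiperiplanar cyclopropane bond swings from C1 to C4 (new C3–C4 bond), a semipinacol three-to-four ring expansion by 1,2-shift that is pushed by the cyclopropanol oxygen and ends in the C1 ketone. The closest known chemistry is the Kulinkovich cyclopropanation of α-hydroxy esters followed by pinacol-type rearrangement of the α-hydroxycyclopropylcarbinols to enantioenriched 2-substituted cyclobutanones; new are the dioxolanone as ester partner, the fully substituted migration terminus and the telescoping into one flask. C4 is the only stereocenter touched: the migrating CH2 enters on the face opposite to the leaving oxygen, so the configuration fixed in step 4 should be inverted, and whichever of the two constitutionally equivalent cyclopropane CH2 groups shifts, the same (S)-ketone results. The step needs ionisation at C4 only (a cyclopropyl cation at C1 is out of reach), a shift that outruns a free planar cation (secured by the strong donor power of the 1-hydroxycyclopropyl group), and attack of titanium at the carbonyl instead of the side-chain alkene (1,1-disubstituted alkenes do not exchange into the titanacyclopropane, and 12 has no α-hydrogen to enolise).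

Step 6
Reactants: 14 (2S)-2-methyl-2-{2-methylidene-12-[4-(tert-butyldimethylsilyloxy)phenyl]dodecyl}cyclobutan-1-one
Product: 15 (5S)-5-methyl-5-{2-methylidene-12-[4-(tert-butyldimethylsilyloxy)phenyl]dodecyl}oxolan-2-one
Conditions: 30% aq H2O2, AcOH, 0 °C to rt
Reagents that add atoms: hydrogen peroxide OO
Why: Baeyer–Villiger oxidation driven by release of cyclobutanone strain, in which the quaternary C4 migrates in preference to CH2 and with retention, while H2O2 in AcOH is too weak an epoxidising agent for the 1,1-disubstituted alkene.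

Step 7
Reactants: 15 (5S)-5-methyl-5-{2-methylidene-12-[4-(tert-butyldimethylsilyloxy)phenyl]dodecyl}oxolan-2-one
Product: 18 (5R)-5-methyl-5-{2-methylidene-12-[4-(tert-butyldimethylsilyloxy)phenyl]dodecyl}furan-2(5H)-one, via lithium enolate 16 (not isolated), via selanyl lactone 17 (not isolated)
Conditions: LDA, THF, −78 °C; PhSeBr, −78 °C; then 30% aq H2O2, pyridine, CH2Cl2, 0 °C to rt
Reagents that add atoms: none
Why: α-Selenenylation of the lactone enolate and selenoxide syn-elimination, which can only place the double bond between C2 and C3 and leave the quaternary C4 untouched (the descriptor changes only through the priority rules).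

Step 8
Reactants: 18 (5R)-5-methyl-5-{2-methylidene-12-[4-(tert-butyldimethylsilyloxy)phenyl]dodecyl}furan-2(5H)-one
Product: 19 (5R)-5-methyl-5-{2-methyl-2-(triethylsilylperoxy)-12-[4-(tert-butyldimethylsilyloxy)phenyl]dodecyl}furan-2(5H)-one (both C6 epimers)
Conditions: Co(acac)2 (10 mol %), Et3SiH (3 equiv), O2 (1 atm), ClCH2CH2Cl, rt
Reagents that add atoms: dioxygen O=O; triethylsilane CC[SiH](CC)CC
Why: Mukaiyama–Isayama hydroperoxysilylation, in which hydrogen-atom transfer to the terminal CH2 of the electron-rich alkene gives the tertiary C6 radical that is trapped by O2 and silane while the electron-poor butenolide is spared; the radical is planar and remote from C4, so no induction is expected and both C6 epimers are carried on.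

Step 9
Reactants: 19 (5R)-5-methyl-5-{2-methyl-2-(triethylsilylperoxy)-12-[4-(tert-butyldimethylsilyloxy)phenyl]dodecyl}furan-2(5H)-one (both C6 epimers)
Product: 21 plakortolide S, via hydroperoxy phenol 20 (not isolated)
Conditions: TBAF, AcOH, THF, 0 °C; then Et2NH (cat.), CF3CH2OH, rt; separation of the C6 epimers on silica gel
Reagents that add atoms: none
Why: Fluoride removes both silyl groups and the amine-catalysed 6-exo-trig oxa-Michael addition of the C6 hydroperoxide can reach C3 only on the butenolide face that carries C5, which sets C3 as R in a cis-fused bicycle, while the protic medium protonates the enolate before it can expel alkoxide; the 6S epimer is then separated from the 6R epimer.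

Compound list
1 | (4-bromophenoxy)(tert-butyl)dimethylsilane | Brc1ccc(O[Si](C)(C)C(C)(C)C)cc1 | starting material
2 | 1,9-dibromononane | BrCCCCCCCCCBr | starting material
3 | 4-(tert-butyldimethylsilyloxy)phenylmagnesium bromide | Br[Mg]c1ccc(O[Si](C)(C)C(C)(C)C)cc1 | intermediate
4 | [4-(9-bromononyl)phenoxy](tert-butyl)dimethylsilane | BrCCCCCCCCCc1ccc(O[Si](C)(C)C(C)(C)C)cc1 | intermediate
5 | 3-bromo-2-(bromomethyl)prop-1-ene | C=C(CBr)CBr | starting material
6 | 9-[4-(tert-butyldimethylsilyloxy)phenyl]nonylmagnesium bromide | Br[Mg]CCCCCCCCCc1ccc(O[Si](C)(C)C(C)(C)C)cc1 | intermediate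
7 | tert-butyl{4-[11-(bromomethyl)dodec-11-en-1-yl]phenoxy}dimethylsilane | C=C(CBr)CCCCCCCCCCc1ccc(O[Si](C)(C)C(C)(C)C)cc1 | intermediate
8 | (S)-lactic acid | C[C@H](O)C(=O)O | starting material
9 | pivalaldehyde | CC(C)(C)C=O | starting material
10 | (2S,5S)-2-tert-butyl-5-methyl-1,3-dioxolan-4-one | C[C@@H]1O[C@H](C(C)(C)C)OC1=O | intermediate
11 | lithium enolate of 10 | [Li+].CC1=C([O-])O[C@@H](C(C)(C)C)O1 | intermediate
12 | (2S,5R)-2-tert-butyl-5-methyl-5-{2-methylidene-12-[4-(tert-butyldimethylsilyloxy)phenyl]dodecyl}-1,3-dioxolan-4-one | C[C@]1(CC(=C)CCCCCCCCCCc2ccc(O[Si](C)(C)C(C)(C)C)cc2)O[C@H](C(C)(C)C)OC1=O | intermediate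
13 | 1-{(2R)-2-hydroxy-4-methylidene-14-[4-(tert-butyldimethylsilyloxy)phenyl]tetradecan-2-yl}cyclopropan-1-ol | C[C@@](O)(CC(=C)CCCCCCCCCCc1ccc(O[Si](C)(C)C(C)(C)C)cc1)C1(O)CC1 | intermediate
14 | (2S)-2-methyl-2-{2-methylidene-12-[4-(tert-butyldimethylsilyloxy)phenyl]dodecyl}cyclobutan-1-one | C[C@@]1(CC(=C)CCCCCCCCCCc2ccc(O[Si](C)(C)C(C)(C)C)cc2)CCC1=O | intermediate
15 | (5S)-5-methyl-5-{2-methylidene-12-[4-(tert-butyldimethylsilyloxy)phenyl]dodecyl}oxolan-2-one | C[C@@]1(CC(=C)CCCCCCCCCCc2ccc(O[Si](C)(C)C(C)(C)C)cc2)CCC(=O)O1 | intermediate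
16 | lithium enolate of 15 | [Li+].C[C@@]1(CC(=C)CCCCCCCCCCc2ccc(O[Si](C)(C)C(C)(C)C)cc2)CC=C([O-])O1 | intermediate
17 | (5R)-5-methyl-5-{2-methylidene-12-[4-(tert-butyldimethylsilyloxy)phenyl]dodecyl}-3-(phenylselanyl)oxolan-2-one (both C3 epimers of the oxolanone) | C[C@@]1(CC(=C)CCCCCCCCCCc2ccc(O[Si](C)(C)C(C)(C)C)cc2)CC([Se]c2ccccc2)C(=O)O1 | intermediate
18 | (5R)-5-methyl-5-{2-methylidene-12-[4-(tert-butyldimethylsilyloxy)phenyl]dodecyl}furan-2(5H)-one | C[C@@]1(CC(=C)CCCCCCCCCCc2ccc(O[Si](C)(C)C(C)(C)C)cc2)C=CC(=O)O1 | intermediate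
19 | (5R)-5-methyl-5-{2-methyl-2-(triethylsilylperoxy)-12-[4-(tert-butyldimethylsilyloxy)phenyl]dodecyl}furan-2(5H)-one (both C6 epimers) | C[C@@]1(CC(C)(OO[Si](CC)(CC)CC)CCCCCCCCCCc2ccc(O[Si](C)(C)C(C)(C)C)cc2)C=CC(=O)O1 | intermediate
20 | (5R)-5-[2-hydroperoxy-12-(4-hydroxyphenyl)-2-methyldodecyl]-5-methylfuran-2(5H)-one (both C6 epimers) | C[C@@]1(CC(C)(OO)CCCCCCCCCCc2ccc(O)cc2)C=CC(=O)O1 | intermediate
21 | plakortolide S, (3R,4R,6S) | C[C@]1(CCCCCCCCCCc2ccc(O)cc2)C[C@@]2(C)OC(=O)C[C@H]2OO1 | target

Total step count: 9
Longest linear sequence: 8 (steps 1, 2, 4, 5, 6, 7, 8, 9)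

Steps most likely to fail

Step 5. Three processes threaten it. The Grignard reagent may add to the activated lactone carbonyl before it is handed to titanium. The acid may open the cyclopropanol instead of expanding it. The shift may also leak through a free cyclopropylcarbinyl cation, with erosion of configuration at C4. The fallback uses known chemistry, sets out from 12 and comes back at 18. It keeps the lactic acid C4–O bond and turns the former carboxyl carbon into C3, which leads to the same (5R)-butenolide. Reduction of 12 with LiAlH4 in Et2O gives (2R)-2-methyl-4-methylidene-14-[4-(tert-butyldimethylsilyloxy)phenyl]tetradecane-1,2-diol F1. Parikh–Doering oxidation (SO3·pyridine, DMSO, Et3N) of the primary alcohol gives (2R)-2-hydroxy-2-methyl-4-methylidene-14-[4-(tert-butyldimethylsilyloxy)phenyl]tetradecanal F2. Still–Gennari olefination ((CF3CH2O)2P(O)CH2CO2Me, KHMDS, 18-crown-6, THF, −78 °C) gives methyl (2Z,4R)-4-hydroxy-4-methyl-6-methylidene-16-[4-(tert-butyldimethylsilyloxy)phenyl]hexadec-2-enoate F3, which lactonises on mildly acidic work-up to 18.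

Step 8. The lack of facial discrimination at the planar C6 radical is inherent and halves the throughput. Hydrogen-atom transfer to the butenolide double bond and reduction of the new O–O bond by the cobalt/silane system may compete as well. The fallback replaces the radical chemistry by a polar sequence, sets out from 18 and comes back at 20. Markovnikov addition of anhydrous HBr (CH2Cl2, −40 °C) gives (5R)-5-{2-bromo-2-methyl-12-[4-(tert-butyldimethylsilyloxy)phenyl]dodecyl}-5-methylfuran-2(5H)-one F4. Silver-assisted perhydrolysis (AgO2CCF3, anhydrous H2O2 in Et2O, 0 °C) gives (5R)-5-{2-hydroperoxy-2-methyl-12-[4-(tert-butyldimethylsilyloxy)phenyl]dodecyl}-5-methylfuran-2(5H)-one F5. Buffered TBAF then frees the phenol to give 20. C6 is again formed as both epimers and resolved after ring closure.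

Step 2. A second substitution of the product allylic bromide and homocoupling of the Grignard reagent may consume the material. The fallback reverses the polarity of the coupling, sets out from 4 and comes back at 7. 2-Methylprop-2-en-1-ol is doubly lithiated (nBuLi, 2 equiv, TMEDA, Et2O) and alkylated with 4 to give 2-methylidene-12-[4-(tert-butyldimethylsilyloxy)phenyl]dodecan-1-ol F6. An Appel reaction (CBr4, PPh3, CH2Cl2) converts this alcohol to 7.

Further compounds
F1 | step 5 | (2R)-2-methyl-4-methylidene-14-[4-(tert-butyldimethylsilyloxy)phenyl]tetradecane-1,2-diol | C[C@@](O)(CC(=C)CCCCCCCCCCc1ccc(O[Si](C)(C)C(C)(C)C)cc1)CO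
F2 | step 5 | (2R)-2-hydroxy-2-methyl-4-methylidene-14-[4-(tert-butyldimethylsilyloxy)phenyl]tetradecanal | C[C@@](O)(CC(=C)CCCCCCCCCCc1ccc(O[Si](C)(C)C(C)(C)C)cc1)C=O
F3 | step 5 | methyl (2Z,4R)-4-hydroxy-4-methyl-6-methylidene-16-[4-(tert-butyldimethylsilyloxy)phenyl]hexadec-2-enoate | C[C@@](O)(CC(=C)CCCCCCCCCCc1ccc(O[Si](C)(C)C(C)(C)C)cc1)/C=C\C(=O)OC
F4 | step 8 | (5R)-5-{2-bromo-2-methyl-12-[4-(tert-butyldimethylsilyloxy)phenyl]dodecyl}-5-methylfuran-2(5H)-one (both C6 epimers) | C[C@@]1(CC(C)(Br)CCCCCCCCCCc2ccc(O[Si](C)(C)C(C)(C)C)cc2)C=CC(=O)O1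
F5 | step 8 | (5R)-5-{2-hydroperoxy-2-methyl-12-[4-(tert-butyldimethylsilyloxy)phenyl]dodecyl}-5-methylfuran-2(5H)-one (both C6 epimers) | C[C@@]1(CC(C)(OO)CCCCCCCCCCc2ccc(O[Si](C)(C)C(C)(C)C)cc2)C=CC(=O)O1
F6 | step 2 | 2-methylidene-12-[4-(tert-butyldimethylsilyloxy)phenyl]dodecan-1-ol | C=C(CO)CCCCCCCCCCc1ccc(O[Si](C)(C)C(C)(C)C)cc1
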